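At early times in Tuesday's run, single product builds up, 7% at 20.0 d and 19% at 100 d, while the over-reaction product, which we take to grow out of the single product, stays inside the scatter.

| flask | substrate | reagent | temperature | remark | time |
|---|---|---|---|---|---|
| Tuesday's | 0.070 M | 0.045 M | −20 °C | run made earlier |  |
| Thursday's | 0.11 M | 0.045 M | 15 °C | run made earlier |  |
| gamma | 0.050 M | 0.0450 M | 25 °C |  | 25 d |
| epsilon | 0.050 M | 0.0450 M | 45 °C |  | 25 d |
| alpha | 0.050 M | 0.0450 M | −15 °C |  | 25 d |
| zeta | 0.050 M | 0.0450 M | 5 °C |  | 25 d |

| run | time / d | single product / % | double product / % | over-reaction product / % |
|---|---|---|---|---|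
| Tuesday's | 20.0 | 7 | 0 | 2 |
| Tuesday's | 60.0 | 13 | 0 | 1 |
| Tuesday's | 100 | 19 | 0 | 0 |
| Tuesday's | 150 | 24 | 4 | 4 |
| Tuesday's | 250 | 27 | 3 | 7 |
| Tuesday's | 300 | 31 | 3 | 6 |
| Thursday's | 8.00 | 9 | 3 | 24 |
| Thursday's | 15.0 | 4 | 0 | 31 |
| Thursday's | 25.0 | 0 | 4 | 35 |
| Thursday's | 30.0 | 1 | 0 | 34 |
| Thursday's | 40.0 | 3 | 1 | 39 |
| Thursday's | 50.0 | 1 | 0 | 40 |

(each reading ± 2 percentage points)

- the flask with the highest share of single product in all that became single product or double product or over-reaction product ("all alike" if they lie within 1.5 percentage points) (gamma / epsilon / alpha / zeta / all alike)
- share of single product in all that became single product or double product or over-reaction product, gamma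
- share of single product in all that became single product or double product or over-reaction product, epsilon
- share of single product in all that became single product or double product or over-reaction product, alpha
- share of single product in all that became single product or double product or over-reaction product, zeta

- the numbers in the tables scatter with a standard deviation of 2 percentage points

We treat the drain of single product as a first-order step with constant k, so the gain in over-reaction product, divided by the mean single product and by the interval, reads k. Tuesday's run, from zero to its last reading, gives 0.00129 /d. Thursday's run, between 8.00 d and 15.0 d, where its total has stopped rising, gives 0.154 /d, which is 119 times as fast. Interpolating ln k in temperature puts alpha at 0.00255 /d, a drain time of 392 d against a run of 25 d. We carry the drain number x, the run length over the drain time, which for alpha is 0.0639. Product made steadily has on average stood for half of the run, so c(over-reaction product)/c(single product) is about half of x, or 3.19%, and by this reckoning the selectivity of alpha comes to 96.9%.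

The weak link is that this leaves out double product. Tuesday's last reading of 3%, close to the scatter, read by the same rule and moved by the same temperature factor, gives alpha a second number of 0.0319. We therefore commit to 95.4% for alpha. Zeta has x = 0.981, too large for this small-x rule, so we say only that zeta lies well below alpha, and the hotter flasks lower still.

The forecast names alpha, with 94% for alpha, 50% for zeta, 1% for gamma and 0.1% for epsilon, and holds that “Double product stays minor.”

The simulation gives alpha: 93.4% for alpha, 32.2% for zeta, 0.848% for gamma and 0.00744% for epsilon.

    substrate + reagent → single product + released group (k = 0.520 /M/h, Ea = 71.0 kJ/mol)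
    reagent + single product ⇌ double product + released group (K = 1.80, k = 0.390 /M/h, Ea = 80.0 kJ/mol, ΔH = −34.0 kJ/mol)
    substrate ⇌ dormant form (K = 2.50, k = 0.00670 /h, Ea = 114 kJ/mol, ΔH = −9.00 kJ/mol)
    single product → over-reaction product (k = 0.0350 /h, Ea = 92.0 kJ/mol)
    (constants at 25 °C)

In alpha at 25 d, over-reaction product stands at 3.61% of single product, against 3.19% from the drain number. The largest single effect on the difference between the hottest and the coldest flask, epsilon minus alpha, is what temperature does to the conversion of single product into over-reaction product: that difference is −93 points with it and 0.16 points without it. The neighbour of alpha at −30 °C has x = 0.00823, and with its double-product number that gives 99.4%; that flask stands at 99.4%.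

(The readings are calculated for substances that don't exist, noise included.)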